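**Retrosynthetic overview**
1. Target 34 ⇐ quinone 33 ⇐ dimethyl ether 32. The hydroquinone is unmasked last, and the C5 ketone comes from oxidation of a C5 carbinol.
2. Aryl–C1 bond: aryllithium 28 + allylic bromide 24.
3. C4–C5 bond (key step): vinylogous Mukaiyama aldol of the C15 enal 18 with silyl dienolate 3; γ-attack delivers the 2E enoate directly.
4. C8–C9 bond and the 6E olefin: acetoacetate dianion alkylation with bromide 10, then Z-enol phosphate / Me2CuLi.
5. C12–C13 bond and the only stereocentre: catalytic asymmetric vinylogous Mukaiyama aldol of 3-methylbut-2-enal with 3. No ring is built; the arene is bought as 4-methoxy-2-methylphenol.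

Numbering: side-chain C1 is the ArCH2 carbon, C5 the ketone, C13 the carbinol. Catalyst A is Denmark's (R,R)-bisphosphoramide: two (R)-N,N'-dimethyl-1,1'-binaphthyl-2,2'-diamine-derived cyclic phosphoric triamides joined through N,N'-dimethylpentane-1,5-diamine.
Assumption: catalyst A/SiCl4 delivers the dienolate to the Re face of a conjugated aldehyde, which gives the R carbinol here; the configuration of 6 is confirmed by Mosher ester analysis before going on.

**Route**

Step 1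
Reactants: 1 methyl 3-methylbut-2-enoate
Product: 3 tert-butyl[(1-methoxy-3-methylbuta-1,3-dien-1-yl)oxy]dimethylsilane, via lithium dienolate 2 (not isolated)
Conditions: LiN(i-Pr)2, THF/DMPU, −78 °C; TBSCl, −78 °C → rt; distil
Reagents that add atoms: tert-butyldimethylsilyl chloride, CC(C)(C)[Si](C)(C)Cl
Why: Kinetic γ-deprotonation of the enoate and O-silylation of the extended enolate give the silyl ketene acetal, whose C1=C2 geometry is immaterial.

Step 2
Reactants: 4 3-methylbut-2-enal; 3 silyl dienolate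
Product: 6 methyl (2E,5R)-5-hydroxy-3,7-dimethylocta-2,6-dienoate, via trichlorosilyl ether 5 (not isolated)
Conditions: SiCl4 (1.1 eq), catalyst A (2 mol %), i-Pr2NEt (10 mol %), CH2Cl2, −78 °C; sat. aq. NaHCO3
Reagents that add atoms: none
Why: In this Lewis-base-activated SiCl4 vinylogous Mukaiyama aldol the phosphoramide-bound SiCl3 cation activates the enal, the dienolate attacks through its γ-carbon on the Re face to set the carbinol as R (C13 of the target), and the s-trans dienolate gives the 2E enoate.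

Step 3
Reactants: 6 hydroxy ester
Product: 7 methyl (2E,5R)-5-[(tert-butyldimethylsilyl)oxy]-3,7-dimethylocta-2,6-dienoate
Conditions: TBSCl, imidazole, DMF, rt
Reagents that add atoms: tert-butyldimethylsilyl chloride, CC(C)(C)[Si](C)(C)Cl
Why: Standard silylation protects the acid-labile allylic alcohol for the organometallic steps without touching the stereocentre.

Step 4
Reactants: 7 silyl ether ester
Product: 8 (2E,5R)-5-[(tert-butyldimethylsilyl)oxy]-3,7-dimethylocta-2,6-dien-1-ol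
Conditions: i-Bu2AlH (2.2 eq), CH2Cl2, −78 °C; Rochelle salt
Reagents that add atoms: none
Why: 1,2-Reduction of the conjugated ester by the aluminium hydride gives the allylic alcohol with the olefin geometry intact.

Step 5
Reactants: 8 allylic alcohol
Product: 10 (2E,5R)-1-bromo-5-[(tert-butyldimethylsilyl)oxy]-3,7-dimethylocta-2,6-diene, via allylic mesylate 9 (not isolated)
Conditions: MsCl, Et3N, THF, −40 °C; LiBr, THF, 0 °C; used crude
Reagents that add atoms: lithium bromide, [Li+].[Br-]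
Why: Mesylation followed by SN2 displacement with bromide is a non-acidic route to the primary allylic bromide that keeps the 2E geometry and the silyl ether.

Step 6
Reactants: 11 methyl acetoacetate; 10 allylic bromide
Product: 13 methyl (6E,9R)-9-[(tert-butyldimethylsilyl)oxy]-7,11-dimethyl-3-oxododeca-6,10-dienoate, via acetoacetate dianion 12 (not isolated)
Conditions: NaH, THF, 0 °C; n-BuLi, 0 °C; then 10, 0 °C → rt; AcOH quench
Reagents that add atoms: none
Why: The Weiler dianion alkylates only at its more reactive terminal (γ) carbon, giving the homologated β-keto ester by SN2 at the primary allylic bromide.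

Step 7
Reactants: 13 β-keto ester
Product: 15 methyl (2Z,6E,9R)-9-[(tert-butyldimethylsilyl)oxy]-3-[(diethoxyphosphoryl)oxy]-7,11-dimethyldodeca-2,6,10-trienoate, via sodium enolate 14 (not isolated)
Conditions: NaH, Et2O, 0 °C; ClP(O)(OEt)2, 0 °C → rt
Reagents that add atoms: diethyl chlorophosphate, CCOP(=O)(Cl)OCC
Why: The chelated U-shaped sodium enolate is trapped on oxygen, giving the Z enol phosphate selectively (O-phosphorylation of a β-keto ester enolate).

Step 8
Reactants: 15 Z enol phosphate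
Product: 16 methyl (2E,6E,9R)-9-[(tert-butyldimethylsilyl)oxy]-3,7,11-trimethyldodeca-2,6,10-trienoate
Conditions: Me2CuLi (3 eq, from CuI + 2 MeLi), Et2O, −78 → −45 °C; aq. NH4Cl
Reagents that add atoms: lithium dimethylcuprate, [Li+].C[Cu-]C
Why: Cuprate addition–elimination on the enol phosphate goes with retention, so the Z phosphate gives the 2E β-methyl enoate (Weiler trisubstituted-olefin synthesis).

Step 9
Reactants: 16 trienoate
Product: 17 (2E,6E,9R)-9-[(tert-butyldimethylsilyl)oxy]-3,7,11-trimethyldodeca-2,6,10-trien-1-ol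
Conditions: i-Bu2AlH (2.2 eq), CH2Cl2, −78 °C; Rochelle salt
Reagents that add atoms: none
Why: 1,2-Reduction of the enoate to the allylic alcohol, as in step 4.

Step 10
Reactants: 17 allylic alcohol
Product: 18 (2E,6E,9R)-9-[(tert-butyldimethylsilyl)oxy]-3,7,11-trimethyldodeca-2,6,10-trienal
Conditions: MnO2 (20 eq), CH2Cl2, rt
Reagents that add atoms: none
Why: MnO2 oxidises the primary allylic alcohol selectively to the enal under neutral conditions without E/Z isomerisation.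

Step 11
Reactants: 18 enal; 3 silyl dienolate
Product: 20 methyl (2E,5R,6E,10E,13R)-13-[(tert-butyldimethylsilyl)oxy]-5-hydroxy-3,7,11,15-tetramethylhexadeca-2,6,10,14-tetraenoate, via trichlorosilyl ether 19 (not isolated)
Conditions: SiCl4 (1.1 eq), catalyst A (2 mol %), i-Pr2NEt (10 mol %), CH2Cl2, −78 °C; sat. aq. NaHCO3
Reagents that add atoms: none
Why: The same vinylogous Mukaiyama aldol joins the C15 enal and the C5 dienolate by exclusive 1,2-addition and γ-attack, forming the C4–C5 bond and the 2E enoate; the catalyst-controlled C5 carbinol (5R expected) is oxidised later, so its configuration is immaterial.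

Step 12
Reactants: 20 hydroxy ester
Product: 21 methyl (2E,5R,6E,10E,13R)-13-[(tert-butyldimethylsilyl)oxy]-3,7,11,15-tetramethyl-5-[(triethylsilyl)oxy]hexadeca-2,6,10,14-tetraenoate
Conditions: Et3SiCl, imidazole, CH2Cl2, 0 °C
Reagents that add atoms: chlorotriethylsilane, CC[Si](Cl)(CC)CC
Why: Silylation with the more labile triethylsilyl group differentiates the C5 oxygen from the C13 silyl ether for later selective release.

Step 13
Reactants: 21 bis-silyl ether ester
Product: 22 (2E,5R,6E,10E,13R)-13-[(tert-butyldimethylsilyl)oxy]-3,7,11,15-tetramethyl-5-[(triethylsilyl)oxy]hexadeca-2,6,10,14-tetraen-1-ol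
Conditions: i-Bu2AlH (2.2 eq), CH2Cl2, −78 °C; Rochelle salt
Reagents that add atoms: none
Why: 1,2-Reduction of the enoate gives the C1 allylic alcohol while both silyl ethers survive.

Step 14
Reactants: 22 allylic alcohol
Product: 24 (2E,5R,6E,10E,13R)-1-bromo-13-[(tert-butyldimethylsilyl)oxy]-3,7,11,15-tetramethyl-5-[(triethylsilyl)oxy]hexadeca-2,6,10,14-tetraene, via allylic mesylate 23 (not isolated)
Conditions: MsCl, Et3N, THF, −40 °C; LiBr, THF, 0 °C; used crude
Reagents that add atoms: lithium bromide, [Li+].[Br-]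
Why: Mesylate formation and SN2 bromide displacement under base-buffered conditions leave the triethylsilyl ether and the 2E olefin untouched.

Step 15
Reactants: 25 4-methoxy-2-methylphenol
Product: 26 2-bromo-4-methoxy-6-methylphenol
Conditions: Br2 (1.0 eq), CH2Cl2, 0 °C
Reagents that add atoms: bromine, BrBr
Why: Electrophilic aromatic bromination goes to the only free position ortho to the strongly directing phenol OH, the para position being blocked.

Step 16
Reactants: 26 bromophenol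
Product: 27 1-bromo-2,5-dimethoxy-3-methylbenzene
Conditions: MeI, K2CO3, acetone, reflux
Reagents that add atoms: iodomethane, CI
Why: Williamson O-methylation of the phenoxide gives the hydroquinone dimethyl ether, which is stable to organolithium chemistry.

Step 17
Reactants: 27 aryl bromide; 24 allylic bromide
Product: 29 (2E,5R,6E,10E,13R)-13-[(tert-butyldimethylsilyl)oxy]-1-(2,5-dimethoxy-3-methylphenyl)-3,7,11,15-tetramethyl-5-[(triethylsilyl)oxy]hexadeca-2,6,10,14-tetraene, via aryllithium 28 (not isolated)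
Conditions: 27 (1.5 eq), n-BuLi, THF, −78 °C; CuBr·SMe2 (10 mol %), then 24, −78 → 0 °C
Reagents that add atoms: none
Why: Bromine–lithium exchange followed by copper-catalysed SN2 allylic substitution attacks the primary carbon (the γ-carbon is fully substituted), keeping the 2E geometry.

Step 18
Reactants: 29 bis-silyl ether
Product: 30 (2E,5R,6E,10E,13R)-13-[(tert-butyldimethylsilyl)oxy]-1-(2,5-dimethoxy-3-methylphenyl)-3,7,11,15-tetramethylhexadeca-2,6,10,14-tetraen-5-ol
Conditions: pyridinium p-toluenesulfonate (0.2 eq), MeOH/CH2Cl2, 0 °C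
Reagents that add atoms: none
Why: Mild acid-catalysed methanolysis cleaves the triethylsilyl ether about a hundred times faster than the tert-butyldimethylsilyl ether.

Step 19
Reactants: 30 C5 alcohol
Product: 31 (2E,6E,10E,13R)-13-[(tert-butyldimethylsilyl)oxy]-1-(2,5-dimethoxy-3-methylphenyl)-3,7,11,15-tetramethylhexadeca-2,6,10,14-tetraen-5-one
Conditions: Dess–Martin periodinane, NaHCO3, CH2Cl2, 0 °C → rt
Reagents that add atoms: none
Why: Buffered Dess–Martin oxidation converts the allylic carbinol into the enone without moving the skipped C2=C3 olefin into conjugation.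

Step 20
Reactants: 31 silyl ether ketone
Product: 32 (2E,6E,10E,13R)-1-(2,5-dimethoxy-3-methylphenyl)-13-hydroxy-3,7,11,15-tetramethylhexadeca-2,6,10,14-tetraen-5-one
Conditions: Bu4NF/AcOH (1:1), THF, 0 °C → rt
Reagents that add atoms: none
Why: Acetic-acid-buffered fluoride desilylation frees the C13 alcohol at near-neutral pH, so the β,γ-unsaturated ketone does not isomerise and the stereocentre is untouched.

Step 21
Reactants: 32 dimethoxyarene
Product: 33 2-[(2E,6E,10E,13R)-13-hydroxy-3,7,11,15-tetramethyl-5-oxohexadeca-2,6,10,14-tetraen-1-yl]-6-methylcyclohexa-2,5-diene-1,4-dione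
Conditions: (NH4)2Ce(NO3)6 (2.5 eq), MeCN/H2O (2:1), 0 °C, 15 min
Reagents that add atoms: water, O
Why: Oxidative demethylation of the para-dimethoxyarene by tetravalent cerium gives the quinone, with water supplying the carbonyl oxygens; the olefins, ketone and alcohol survive the short cold exposure.

Step 22
Reactants: 33 quinone
Product: 34 (2E,6E,10E,13R)-1-(2,5-dihydroxy-3-methylphenyl)-13-hydroxy-3,7,11,15-tetramethylhexadeca-2,6,10,14-tetraen-5-one
Conditions: Na2S2O4 (excess), Et2O/H2O, rt, 10 min, under Ar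
Reagents that add atoms: none
Why: Dithionite reduces the quinone to the hydroquinone within minutes at neutral pH and does not touch the enone or olefins under these conditions.

**Compound list**
1 | methyl 3-methylbut-2-enoate | COC(=O)C=C(C)C | starting material
2 | lithium 1-methoxy-3-methylbuta-1,3-dien-1-olate | [Li+].COC([O-])=CC(C)=C | intermediate
3 | tert-butyl[(1-methoxy-3-methylbuta-1,3-dien-1-yl)oxy]dimethylsilane (C1=C2 geometry immaterial) | COC(O[Si](C)(C)C(C)(C)C)=CC(C)=C | intermediate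
4 | 3-methylbut-2-enal | CC(C)=CC=O | starting material
5 | methyl (2E,5R)-3,7-dimethyl-5-[(trichlorosilyl)oxy]octa-2,6-dienoate | CC(C)=C[C@H](O[Si](Cl)(Cl)Cl)C/C(C)=C/C(=O)OC | intermediate
6 | methyl (2E,5R)-5-hydroxy-3,7-dimethylocta-2,6-dienoate | CC(C)=C[C@H](O)C/C(C)=C/C(=O)OC | intermediate
7 | methyl (2E,5R)-5-[(tert-butyldimethylsilyl)oxy]-3,7-dimethylocta-2,6-dienoate | CC(C)=C[C@H](O[Si](C)(C)C(C)(C)C)C/C(C)=C/C(=O)OC | intermediate
8 | (2E,5R)-5-[(tert-butyldimethylsilyl)oxy]-3,7-dimethylocta-2,6-dien-1-ol | CC(C)=C[C@H](O[Si](C)(C)C(C)(C)C)C/C(C)=C/CO | intermediate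
9 | (2E,5R)-5-[(tert-butyldimethylsilyl)oxy]-3,7-dimethylocta-2,6-dien-1-yl methanesulfonate | CC(C)=C[C@H](O[Si](C)(C)C(C)(C)C)C/C(C)=C/COS(C)(=O)=O | intermediate
10 | (2E,5R)-1-bromo-5-[(tert-butyldimethylsilyl)oxy]-3,7-dimethylocta-2,6-diene | CC(C)=C[C@H](O[Si](C)(C)C(C)(C)C)C/C(C)=C/CBr | intermediate
11 | methyl acetoacetate | CC(=O)CC(=O)OC | starting material
12 | sodium lithium dianion of methyl acetoacetate | [Na+].[Li+].C=C([O-])C=C([O-])OC | intermediate
13 | methyl (6E,9R)-9-[(tert-butyldimethylsilyl)oxy]-7,11-dimethyl-3-oxododeca-6,10-dienoate | CC(C)=C[C@H](O[Si](C)(C)C(C)(C)C)C/C(C)=C/CCC(=O)CC(=O)OC | intermediate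
14 | sodium (2Z) enolate of 13 | [Na+].CC(C)=C[C@H](O[Si](C)(C)C(C)(C)C)C/C(C)=C/CC/C([O-])=C/C(=O)OC | intermediate
15 | methyl (2Z,6E,9R)-9-[(tert-butyldimethylsilyl)oxy]-3-[(diethoxyphosphoryl)oxy]-7,11-dimethyldodeca-2,6,10-trienoate | CC(C)=C[C@H](O[Si](C)(C)C(C)(C)C)C/C(C)=C/CC/C(OP(=O)(OCC)OCC)=C/C(=O)OC | intermediate
16 | methyl (2E,6E,9R)-9-[(tert-butyldimethylsilyl)oxy]-3,7,11-trimethyldodeca-2,6,10-trienoate | CC(C)=C[C@H](O[Si](C)(C)C(C)(C)C)C/C(C)=C/CC/C(C)=C/C(=O)OC | intermediate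
17 | (2E,6E,9R)-9-[(tert-butyldimethylsilyl)oxy]-3,7,11-trimethyldodeca-2,6,10-trien-1-ol | CC(C)=C[C@H](O[Si](C)(C)C(C)(C)C)C/C(C)=C/CC/C(C)=C/CO | intermediate
18 | (2E,6E,9R)-9-[(tert-butyldimethylsilyl)oxy]-3,7,11-trimethyldodeca-2,6,10-trienal | CC(C)=C[C@H](O[Si](C)(C)C(C)(C)C)C/C(C)=C/CC/C(C)=C/C=O | intermediate
19 | methyl (2E,5R,6E,10E,13R)-13-[(tert-butyldimethylsilyl)oxy]-3,7,11,15-tetramethyl-5-[(trichlorosilyl)oxy]hexadeca-2,6,10,14-tetraenoate | CC(C)=C[C@H](O[Si](C)(C)C(C)(C)C)C/C(C)=C/CC/C(C)=C/[C@H](O[Si](Cl)(Cl)Cl)C/C(C)=C/C(=O)OC | intermediate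
20 | methyl (2E,5R,6E,10E,13R)-13-[(tert-butyldimethylsilyl)oxy]-5-hydroxy-3,7,11,15-tetramethylhexadeca-2,6,10,14-tetraenoate | CC(C)=C[C@H](O[Si](C)(C)C(C)(C)C)C/C(C)=C/CC/C(C)=C/[C@H](O)C/C(C)=C/C(=O)OC | intermediate
21 | methyl (2E,5R,6E,10E,13R)-13-[(tert-butyldimethylsilyl)oxy]-3,7,11,15-tetramethyl-5-[(triethylsilyl)oxy]hexadeca-2,6,10,14-tetraenoate | CC(C)=C[C@H](O[Si](C)(C)C(C)(C)C)C/C(C)=C/CC/C(C)=C/[C@H](O[Si](CC)(CC)CC)C/C(C)=C/C(=O)OC | intermediate
22 | (2E,5R,6E,10E,13R)-13-[(tert-butyldimethylsilyl)oxy]-3,7,11,15-tetramethyl-5-[(triethylsilyl)oxy]hexadeca-2,6,10,14-tetraen-1-ol | CC(C)=C[C@H](O[Si](C)(C)C(C)(C)C)C/C(C)=C/CC/C(C)=C/[C@H](O[Si](CC)(CC)CC)C/C(C)=C/CO | intermediate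
23 | (2E,5R,6E,10E,13R)-13-[(tert-butyldimethylsilyl)oxy]-3,7,11,15-tetramethyl-5-[(triethylsilyl)oxy]hexadeca-2,6,10,14-tetraen-1-yl methanesulfonate | CC(C)=C[C@H](O[Si](C)(C)C(C)(C)C)C/C(C)=C/CC/C(C)=C/[C@H](O[Si](CC)(CC)CC)C/C(C)=C/COS(C)(=O)=O | intermediate
24 | (2E,5R,6E,10E,13R)-1-bromo-13-[(tert-butyldimethylsilyl)oxy]-3,7,11,15-tetramethyl-5-[(triethylsilyl)oxy]hexadeca-2,6,10,14-tetraene | CC(C)=C[C@H](O[Si](C)(C)C(C)(C)C)C/C(C)=C/CC/C(C)=C/[C@H](O[Si](CC)(CC)CC)C/C(C)=C/CBr | intermediate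
25 | 4-methoxy-2-methylphenol | COc1ccc(O)c(C)c1 | starting material
26 | 2-bromo-4-methoxy-6-methylphenol | COc1cc(C)c(O)c(Br)c1 | intermediate
27 | 1-bromo-2,5-dimethoxy-3-methylbenzene | COc1cc(C)c(OC)c(Br)c1 | intermediate
28 | (2,5-dimethoxy-3-methylphenyl)lithium | [Li]c1cc(OC)cc(C)c1OC | intermediate
29 | (2E,5R,6E,10E,13R)-13-[(tert-butyldimethylsilyl)oxy]-1-(2,5-dimethoxy-3-methylphenyl)-3,7,11,15-tetramethyl-5-[(triethylsilyl)oxy]hexadeca-2,6,10,14-tetraene | CC(C)=C[C@H](O[Si](C)(C)C(C)(C)C)C/C(C)=C/CC/C(C)=C/[C@H](O[Si](CC)(CC)CC)C/C(C)=C/Cc1cc(OC)cc(C)c1OC | intermediate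
30 | (2E,5R,6E,10E,13R)-13-[(tert-butyldimethylsilyl)oxy]-1-(2,5-dimethoxy-3-methylphenyl)-3,7,11,15-tetramethylhexadeca-2,6,10,14-tetraen-5-ol | CC(C)=C[C@H](O[Si](C)(C)C(C)(C)C)C/C(C)=C/CC/C(C)=C/[C@H](O)C/C(C)=C/Cc1cc(OC)cc(C)c1OC | intermediate
31 | (2E,6E,10E,13R)-13-[(tert-butyldimethylsilyl)oxy]-1-(2,5-dimethoxy-3-methylphenyl)-3,7,11,15-tetramethylhexadeca-2,6,10,14-tetraen-5-one | CC(C)=C[C@H](O[Si](C)(C)C(C)(C)C)C/C(C)=C/CC/C(C)=C/C(=O)C/C(C)=C/Cc1cc(OC)cc(C)c1OC | intermediate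
32 | (2E,6E,10E,13R)-1-(2,5-dimethoxy-3-methylphenyl)-13-hydroxy-3,7,11,15-tetramethylhexadeca-2,6,10,14-tetraen-5-one | CC(C)=C[C@H](O)C/C(C)=C/CC/C(C)=C/C(=O)C/C(C)=C/Cc1cc(OC)cc(C)c1OC | intermediate
33 | 2-[(2E,6E,10E,13R)-13-hydroxy-3,7,11,15-tetramethyl-5-oxohexadeca-2,6,10,14-tetraen-1-yl]-6-methylcyclohexa-2,5-diene-1,4-dione | CC(C)=C[C@H](O)C/C(C)=C/CC/C(C)=C/C(=O)C/C(C)=C/CC1=CC(=O)C=C(C)C1=O | intermediate
34 | (2E,6E,10E,13R)-1-(2,5-dihydroxy-3-methylphenyl)-13-hydroxy-3,7,11,15-tetramethylhexadeca-2,6,10,14-tetraen-5-one | CC(C)=C[C@H](O)C/C(C)=C/CC/C(C)=C/C(=O)C/C(C)=C/Cc1cc(O)cc(C)c1O | target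

**Step count and risks**
Total steps: 22. Longest linear sequence: 20 steps (steps 1–14, then 17–22); the arene branch is steps 15–16.

Most likely to fail:

Step 2 (enantio- and E-selectivity of the asymmetric vinylogous aldol on a β,β-disubstituted enal). The fallback sets out from 4 and comes back at 7. The dienolate is changed to an acetoacetate equivalent and the trisubstituted olefin is built afterwards. 2,2,6-Trimethyl-4H-1,3-dioxin-4-one is converted with LiN(i-Pr)2/Me3SiCl into 2,2-dimethyl-6-methylidene-4-[(trimethylsilyl)oxy]-4H-1,3-dioxine F1. Addition of F1 to 4, catalysed by Cu(OTf)2/Tol-BINAP/Bu4N[Ph3SiF2] (the ligand enantiomer that gives Re-face addition), followed by acidic work-up gives 6-[(2R)-2-hydroxy-4-methylpent-3-en-1-yl]-2,2-dimethyl-4H-1,3-dioxin-4-one F2. Silylation (TBSCl, imidazole) gives 6-[(2R)-2-[(tert-butyldimethylsilyl)oxy]-4-methylpent-3-en-1-yl]-2,2-dimethyl-4H-1,3-dioxin-4-one F3. Thermolysis in MeOH/toluene at 110 °C gives methyl (5R)-5-[(tert-butyldimethylsilyl)oxy]-7-methyl-3-oxooct-6-enoate F4. NaH/ClP(O)(OEt)2 gives methyl (2Z,5R)-5-[(tert-butyldimethylsilyl)oxy]-3-[(diethoxyphosphoryl)oxy]-7-methylocta-2,6-dienoate F5, and Me2CuLi converts F5 into 7.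

Step 17 (aryllithium coupling on the advanced allylic bromide: elimination, SN2', loss of precious material). The fallback sets out from 28 and 18 and comes back at 31. The aryl–allyl bond is made on a cheap C5 unit and the fragments are joined by an α-selective carbonyl allylation. 28 with 1-bromo-3-methylbut-2-ene gives 2,5-dimethoxy-1-methyl-3-(3-methylbut-2-en-1-yl)benzene F6. SeO2 (cat.)/t-BuOOH, then NaBH4, gives (2E)-4-(2,5-dimethoxy-3-methylphenyl)-2-methylbut-2-en-1-ol F7. MsCl/LiCl/s-collidine in DMF gives 1-[(2E)-4-chloro-3-methylbut-2-en-1-yl]-2,5-dimethoxy-3-methylbenzene F8. Active barium metal (from BaI2 and lithium biphenylide, THF, −78 °C) turns F8 into the allylbarium reagent, which adds through its α-carbon with retained E geometry to enal 18. This gives the C5-epimeric mixture (2E,6E,10E,13R)-13-[(tert-butyldimethylsilyl)oxy]-1-(2,5-dimethoxy-3-methylphenyl)-3,7,11,15-tetramethylhexadeca-2,6,10,14-tetraen-5-ol F9, which Dess–Martin oxidation converts into 31.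

Step 21 (acidic cerium oxidation in the presence of the free, ionisable allylic alcohol). The fallback sets out from 31 and comes back at 34. The order of unmasking is changed so that the carbinol stays silylated during the oxidation. (NH4)2Ce(NO3)6 on 31 gives 2-[(2E,6E,10E,13R)-13-[(tert-butyldimethylsilyl)oxy]-3,7,11,15-tetramethyl-5-oxohexadeca-2,6,10,14-tetraen-1-yl]-6-methylcyclohexa-2,5-diene-1,4-dione F10. Na2S2O4 gives (2E,6E,10E,13R)-13-[(tert-butyldimethylsilyl)oxy]-1-(2,5-dihydroxy-3-methylphenyl)-3,7,11,15-tetramethylhexadeca-2,6,10,14-tetraen-5-one F11. HF·pyridine/pyridine in THF at 0 °C under Ar then gives 34.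

**Further compounds**
F1 | step 2 | 2,2-dimethyl-6-methylidene-4-[(trimethylsilyl)oxy]-4H-1,3-dioxine | C=C1C=C(O[Si](C)(C)C)OC(C)(C)O1
F2 | step 2 | 6-[(2R)-2-hydroxy-4-methylpent-3-en-1-yl]-2,2-dimethyl-4H-1,3-dioxin-4-one | CC(C)=C[C@H](O)CC1=CC(=O)OC(C)(C)O1
F3 | step 2 | 6-[(2R)-2-[(tert-butyldimethylsilyl)oxy]-4-methylpent-3-en-1-yl]-2,2-dimethyl-4H-1,3-dioxin-4-one | CC(C)=C[C@H](O[Si](C)(C)C(C)(C)C)CC1=CC(=O)OC(C)(C)O1
F4 | step 2 | methyl (5R)-5-[(tert-butyldimethylsilyl)oxy]-7-methyl-3-oxooct-6-enoate | CC(C)=C[C@H](O[Si](C)(C)C(C)(C)C)CC(=O)CC(=O)OC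
F5 | step 2 | methyl (2Z,5R)-5-[(tert-butyldimethylsilyl)oxy]-3-[(diethoxyphosphoryl)oxy]-7-methylocta-2,6-dienoate | CC(C)=C[C@H](O[Si](C)(C)C(C)(C)C)C/C(OP(=O)(OCC)OCC)=C/C(=O)OC
F6 | step 17 | 2,5-dimethoxy-1-methyl-3-(3-methylbut-2-en-1-yl)benzene | COc1cc(C)c(OC)c(CC=C(C)C)c1
F7 | step 17 | (2E)-4-(2,5-dimethoxy-3-methylphenyl)-2-methylbut-2-en-1-ol | COc1cc(C)c(OC)c(C/C=C(\C)CO)c1
F8 | step 17 | 1-[(2E)-4-chloro-3-methylbut-2-en-1-yl]-2,5-dimethoxy-3-methylbenzene | COc1cc(C)c(OC)c(C/C=C(\C)CCl)c1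
F9 | step 17 | (2E,6E,10E,13R)-13-[(tert-butyldimethylsilyl)oxy]-1-(2,5-dimethoxy-3-methylphenyl)-3,7,11,15-tetramethylhexadeca-2,6,10,14-tetraen-5-ol (C5 epimer mixture) | CC(C)=C[C@H](O[Si](C)(C)C(C)(C)C)C/C(C)=C/CC/C(C)=C/C(O)C/C(C)=C/Cc1cc(OC)cc(C)c1OC
F10 | step 21 | 2-[(2E,6E,10E,13R)-13-[(tert-butyldimethylsilyl)oxy]-3,7,11,15-tetramethyl-5-oxohexadeca-2,6,10,14-tetraen-1-yl]-6-methylcyclohexa-2,5-diene-1,4-dione | CC(C)=C[C@H](O[Si](C)(C)C(C)(C)C)C/C(C)=C/CC/C(C)=C/C(=O)C/C(C)=C/CC1=CC(=O)C=C(C)C1=O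
F11 | step 21 | (2E,6E,10E,13R)-13-[(tert-butyldimethylsilyl)oxy]-1-(2,5-dihydroxy-3-methylphenyl)-3,7,11,15-tetramethylhexadeca-2,6,10,14-tetraen-5-one | CC(C)=C[C@H](O[Si](C)(C)C(C)(C)C)C/C(C)=C/CC/C(C)=C/C(=O)C/C(C)=C/Cc1cc(O)cc(C)c1O
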